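The 19-membered ring is opened at the CH2–CH2 bridge between the para-phenylene ring (B) and the phenol-bearing ring (C): its two benzylic carbons are read as two aryl aldehydes. An open-chain dialdehyde that already holds all four benzene rings, both diaryl ether oxygens and the saturated bridge between the methoxy ring (A) and the meta-phenylene ring (D) is closed by an intramolecular McMurry coupling, which forms the macrocycle as a (Z)-stilbene in one operation. One final hydrogenation saturates the new bridge and frees the phenol. The precursor is built linearly by B-alkyl Suzuki coupling, SNAr and Ullmann etherification; the flexible A–D bridge and the two ether bends let the chain fold.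

Key step: step 4

Remark: the target SMILES contains no stereocentre and the macrocycle is treated as conformationally mobile, so the route has no configuration to control; the alkene geometry of 9 is erased in step 5.

Step 1
Reactants: 1 3-bromostyrene; 2 5-iodo-2-methoxyphenol
Product: 4 5-[2-(3-bromophenyl)ethyl]-2-methoxyphenol, via B-alkyl-9-BBN adduct 3 (not isolated)
Conditions: 1 (1.1 equiv), 9-BBN (0.5 M in THF), 0 °C to rt; then 2, PdCl2(dppf) (3 mol %), 3 M aq NaOH, THF, rt to 40 °C
Reagents that add atoms: none
Why: 9-BBN should add anti-Markovnikov to the vinyl group, and the primary alkylborane should then couple in a B-alkyl Suzuki–Miyaura reaction only at the C–I bond of 2, because oxidative addition of Pd(0)/dppf into aryl C–I is far faster than into aryl C–Br at this temperature and the phenoxide is inert.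

Step 2
Reactants: 4 5-[2-(3-bromophenyl)ethyl]-2-methoxyphenol; 5 4-fluorobenzaldehyde
Product: 6 4-{5-[2-(3-bromophenyl)ethyl]-2-methoxyphenoxy}benzaldehyde
Conditions: K2CO3, DMF, 120 °C
Reagents that add atoms: none
Why: Nucleophilic aromatic substitution (SNAr), in which the phenoxide of 4 displaces the fluoride para to the formyl group through a Meisenheimer intermediate, while the unactivated aryl bromide cannot react without a metal.

Step 3
Reactants: 6 4-{5-[2-(3-bromophenyl)ethyl]-2-methoxyphenoxy}benzaldehyde; 7 4-(benzyloxy)-3-hydroxybenzaldehyde
Product: 8 4-(benzyloxy)-3-(3-{2-[3-(4-formylphenoxy)-4-methoxyphenyl]ethyl}phenoxy)benzaldehyde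
Conditions: 7 (1.5 equiv), CuI (10 mol %), N,N-dimethylglycine hydrochloride (30 mol %), Cs2CO3, 1,4-dioxane, 90 °C
Reagents that add atoms: none
Why: Ligand-accelerated Ullmann diaryl ether synthesis, in which Cu(I)/amino acid should couple the caesium phenoxide of 7 with the aryl bromide under conditions mild enough for both aldehydes and the benzyl ether, ortho-alkoxy phenols being accepted substrates of this reaction.

Step 4
Reactants: 8 4-(benzyloxy)-3-(3-{2-[3-(4-formylphenoxy)-4-methoxyphenyl]ethyl}phenoxy)benzaldehyde
Product: 9 macrocyclic (Z)-stilbene, the O-benzyl ether of the target with a (Z)-CH=CH bridge between ring B and ring C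
Conditions: TiCl4, Zn dust, pyridine, THF, reflux; 8 added by syringe pump over about 20 h (final about 1 mM); aq K2CO3 work-up
Reagents that add atoms: none
Why: Low-valent titanium should transfer single electrons to both aryl aldehydes, the two ketyl centres combine to a titanium-bound pinacolate, and at reflux both C–O bonds are cleaved on the oxophilic metal to leave the C=C bond; this is an intramolecular McMurry coupling, a known way to close dialdehydes to macrocyclic stilbenes and cyclophanes. The 19-membered ring is closed end to end by C–C bond formation between the two former formyl carbons, so the new alkene is endocyclic and bridges ring B and ring C. No stereocentre is formed; the alkene is expected to be Z, because an E-stilbene would hold the two ether oxygens too far apart for the rest of the ring to span, and its geometry is erased in step 5 in any case. The selectivity needed is ring closure over intermolecular coupling, which slow addition into excess reagent (pseudo-high dilution) should secure, helped by the two C–O–C bends of about 120° and the flexible CH2–CH2 bridge between rings A and D that let the chain ends meet. The aryl benzyl ether, the methyl ether and the diaryl ethers are inert to the reagent, and no aryl halide remains at this stage.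

Step 5
Reactants: 9 macrocyclic (Z)-stilbene benzyl ether
Product: 10 target CNP0132125.0
Conditions: H2 (1 atm), 10% Pd/C, EtOAc/MeOH, rt
Reagents that add atoms: none
Why: Heterogeneous catalytic hydrogenation should saturate the stilbene C=C and hydrogenolyse the benzylic C–O bond of the aryl benzyl ether in the same operation, while the diaryl ethers and the aryl methyl ether stay intact and no stereocentre arises.

Compound list
1 | 3-bromostyrene (1-bromo-3-ethenylbenzene) | C=Cc1cccc(Br)c1 | starting material
2 | 5-iodo-2-methoxyphenol | COc1ccc(I)cc1O | starting material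
3 | 9-[2-(3-bromophenyl)ethyl]-9-borabicyclo[3.3.1]nonane | Brc1cccc(CCB2C3CCCC2CCC3)c1 | intermediate
4 | 5-[2-(3-bromophenyl)ethyl]-2-methoxyphenol | COc1ccc(CCc2cccc(Br)c2)cc1O | intermediate
5 | 4-fluorobenzaldehyde | O=Cc1ccc(F)cc1 | starting material
6 | 4-{5-[2-(3-bromophenyl)ethyl]-2-methoxyphenoxy}benzaldehyde | COc1ccc(CCc2cccc(Br)c2)cc1Oc1ccc(C=O)cc1 | intermediate
7 | 4-(benzyloxy)-3-hydroxybenzaldehyde | O=Cc1ccc(OCc2ccccc2)c(O)c1 | starting material
8 | 4-(benzyloxy)-3-(3-{2-[3-(4-formylphenoxy)-4-methoxyphenyl]ethyl}phenoxy)benzaldehyde | COc1ccc(CCc2cccc(Oc3cc(C=O)ccc3OCc3ccccc3)c2)cc1Oc1ccc(C=O)cc1 | intermediate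
9 | macrocyclic (Z)-stilbene, O-benzyl ether of the target with a (Z)-CH=CH bridge between ring B and ring C | COc1ccc2cc1Oc1ccc(cc1)/C=C\c1ccc(OCc3ccccc3)c(c1)Oc1cccc(c1)CC2 | intermediate
10 | CNP0132125.0 | COc1ccc2cc1Oc1ccc(cc1)CCc1ccc(O)c(c1)Oc1cccc(c1)CC2 | target

Total step count: 5
Longest linear sequence: 5 (steps 1 to 5, from 3-bromostyrene)

Steps most likely to fail

Step 4. Intermolecular carbonyl coupling may outrun ring closure and give oligomers, or the reaction may stall at the pinacolate because deoxygenation has to deliver a Z-alkene inside the ring. The fallback sets out from 8 and changes the ring-closing reaction to olefin metathesis. Double Wittig methylenation (Ph3PCH3Br, KOt-Bu, THF, 0 °C to rt) should give the bis-styrene 1-(benzyloxy)-4-ethenyl-2-(3-{2-[3-(4-ethenylphenoxy)-4-methoxyphenyl]ethyl}phenoxy)benzene F1. Ring-closing metathesis of F1 (second-generation Grubbs catalyst, toluene, about 1 mM, 60–80 °C, loss of ethene) is reversible and should settle on the only strain-free cyclic alkene. The fallback comes back to the route at 9.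

Step 1. Oxidative addition into the C–Br bond of the alkylborane may compete once the iodide runs low and give head-to-tail oligomers, and transmetalation of the alkylborane to the electron-rich iodophenoxide–palladium species may be slow enough for protodeboronation to intervene. The fallback sets out from 1 and 2 and avoids the organoborane. A phosphine-free Heck reaction (Pd(OAc)2, Et3N, DMF, 80 °C), which touches only the C–I bond, should give (E)-5-[2-(3-bromophenyl)ethenyl]-2-methoxyphenol F2. Diimide reduction of F2 (TsNHNH2, NaOAc, THF/H2O, reflux) saturates the alkene without touching the aryl bromide. The fallback comes back to the route at 4.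

Step 3. C–O bond formation with the hindered ortho-benzyloxy phenol may be slow, so that protodebromination and base-induced degradation of the aldehydes take over at the temperature needed. The fallback sets out from 6 and inverts the polarity of the aryl partner. Miyaura borylation (B2pin2, PdCl2(dppf), KOAc, dioxane, 80 °C) should give 4-(2-methoxy-5-{2-[3-(4,4,5,5-tetramethyl-1,3,2-dioxaborolan-2-yl)phenyl]ethyl}phenoxy)benzaldehyde F3. Oxidative Chan–Lam coupling of F3 with 7 (Cu(OAc)2, pyridine, B(OH)3, 4 Å MS, MeCN, air, 60–80 °C) then forms the diaryl ether under near-neutral conditions. The fallback comes back to the route at 8.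

Further compounds
F1 | step 4 | 1-(benzyloxy)-4-ethenyl-2-(3-{2-[3-(4-ethenylphenoxy)-4-methoxyphenyl]ethyl}phenoxy)benzene | COc1ccc(CCc2cccc(Oc3cc(C=C)ccc3OCc3ccccc3)c2)cc1Oc1ccc(C=C)cc1
F2 | step 1 | (E)-5-[2-(3-bromophenyl)ethenyl]-2-methoxyphenol | COc1ccc(/C=C/c2cccc(Br)c2)cc1O
F3 | step 3 | 4-(2-methoxy-5-{2-[3-(4,4,5,5-tetramethyl-1,3,2-dioxaborolan-2-yl)phenyl]ethyl}phenoxy)benzaldehyde | COc1ccc(CCc2cccc(B3OC(C)(C)C(C)(C)O3)c2)cc1Oc1ccc(C=O)cc1
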